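(All runs come from a simulation on assumed constants; noise was put on by code.)

| flask | starting material | reagent | second substrate | third substrate | remark | time |
|---|---|---|---|---|---|---|
| south | 1.4 M | 1.05 equiv | 0.50 equiv | 0.34 equiv | run made earlier |  |
| north | 1.4 M | 1.05 equiv | 0.50 equiv | 0.61 equiv | run made earlier |  |
| west | 1.4 M | 1.05 equiv | 0.50 equiv | 0.84 equiv | run made earlier |  |
| epsilon | 1.4 M | 1.05 equiv | 0.500 equiv | 0.330 equiv |  | 12 min |
| beta | 1.4 M | 1.05 equiv | 0.500 equiv | 1.00 equiv |  | 12 min |

| run | time / min | target / % | starting material / % |
|---|---|---|---|
| south | 0.667 | 7.0 | 92.1 |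
| south | 1.50 | 11.2 | 87.4 |
| south | 4.00 | 23.0 | 73.4 |
| south | 8.00 | 29.4 | 63.1 |
| north | 1.00 | 9.2 | 91.0 |
| north | 3.00 | 16.3 | 80.2 |
| north | 5.00 | 21.5 | 74.2 |
| north | 8.00 | 23.7 | 70.4 |
| west | 2.00 | 12.4 | 87.1 |
| west | 4.00 | 16.5 | 79.7 |
| west | 6.00 | 18.2 | 78.7 |
| west | 8.00 | 18.1 | 76.4 |

(scatter of a reading: 1 percentage point)



1. which of the two ends with the higher amount of target, in percent of the starting material charged ("neither" if they lie within 2 percentage points) (epsilon / beta / neither)
2. target at the end, in percent of the starting material charged, epsilon
3. target at the end, in percent of the starting material charged, beta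

West levels off at 18.2 % of target with 0.84 equiv of third substrate, and the two multiplied give a reading of 15.3 %. I call this the stall product: the level at which target stops, times the equivalents of third substrate. North, nearly flat at its last reading, gives 14.5 %, so I take the stall level to fall as one over the third substrate, as if third substrate and starting material drew on one shared reagent.

For beta, the top of my bracket is west's 18.2 %, since beta holds more third substrate. The bottom comes from counting turnovers: if each third substrate takes one reagent, its whole charge still leaves 5.00 % of the starting material's amount. Inside that bracket the stall product gives my estimate, 15.3 %, which is an estimate and no bound.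

For epsilon, the bottom is south's last 29.4 %, still climbing, with 0.34 equiv of third substrate and 4.00 min less time. The top is the stall level, 46.3 %, which epsilon reaches only if its reagent is finished by 12 min. I expect epsilon to end higher.

The forecast reasons that “Starting material stalls along with target”. It gives 33.5 % for epsilon (30 % to 38 %), inside my bracket for epsilon, and 15 % for beta (12.5 % to 17 %), inside my bracket for beta but lower than my estimate.

The flasks give 31.4 % of target in epsilon and 14.0 % in beta, so epsilon ends higher.

    second substrate + reagent → second product (k = 0.00950 M⁻¹ min⁻¹)
    2 second substrate → self-condensation product (k = 0.720 M⁻¹ min⁻¹)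
    third substrate + reagent → third product (k = 0.500 M⁻¹ min⁻¹)
    starting material + reagent → target (k = 0.0790 M⁻¹ min⁻¹)
    target ⇌ isomer of the product (K = 23.0, k = 0.0510 min⁻¹)

Beta's stall product is 14.0 %, near west's 15.3 %, with 2.2 % of its reagent charge left at 12.0 min. Epsilon's is 10.3 %, lower than west's, with 24 % of its reagent charge left. At the start of beta, third substrate uses reagent 6.3 times as fast as starting material does. At 12.0 min in beta, that ratio is still 1.7.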